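## Retrosynthetic overview

1. Target ⇒ bis-MOM chalcone ⇒ Claisen–Schmidt aldol condensation of a dihydrobenzofuranyl methyl ketone with 4-(methoxymethoxy)benzaldehyde (key C–C bond, last skeletal bond made).
2. Methyl ketone ⇒ MOM-directed ortho-lithiation/acetylation of a 4-oxygenated 2,3-dihydrobenzofuran.
3. Dihydrofuran ring ⇒ 5-exo opening of a cis-2,3-epoxyneryl resorcinol by its own phenoxide, with inversion at the secondary epoxide carbon.
4. Epoxyneryl arene ⇒ Cu-catalysed coupling of a 2,6-bis(allyloxy)phenyl Grignard with (2R,3S)-2,3-epoxyneryl tosylate ⇒ Sharpless epoxidation of nerol sets both stereocentres.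
5. Ring order: both benzene rings are bought; the dihydrofuran is the only ring built (step 6), before acetylation and the aldol.

Assumption: the SMILES is read as (2S) at the dihydrofuran carbon, (S) at the tertiary carbinol carbon and E at the enone; the trans-epoxide from geraniol would give the wrong diastereomer, so nerol is used.

## Route

Step 1
Reactants: 1 nerol
Product: 2 (2R,3S)-2,3-epoxynerol
Conditions: Ti(OiPr)4 (10 mol%), D-(−)-diethyl tartrate (12 mol%), t-BuOOH (2 equiv, in decane), 4 Å MS, CH2Cl2, −20 °C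
Reagents that add atoms: tert-butyl hydroperoxide, CC(C)(C)OO
Why: Sharpless asymmetric epoxidation oxidises only the allylic-alcohol alkene, and with D-(−)-DET gives the (2R,3S) cis-epoxide (typically 90–95% ee for nerol), so C3 is already the (S) carbinol centre and C2 awaits one inversion.

Step 2
Reactants: 2 (2R,3S)-2,3-epoxynerol
Product: 3 (2R,3S)-2,3-epoxyneryl 4-methylbenzenesulfonate
Conditions: TsCl, Et3N, DMAP (cat.), CH2Cl2, 0 °C
Reagents that add atoms: p-toluenesulfonyl chloride, Cc1ccc(cc1)S(=O)(=O)Cl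
Why: Sulfonylation of the primary alcohol makes C1 a leaving group without touching either stereocentre.

Step 3
Reactants: 4 resorcinol
Product: 5 2-iodoresorcinol
Conditions: I2, NaHCO3, H2O, 0 °C → rt
Reagents that add atoms: iodine, II
Why: Electrophilic aromatic iodination in mildly basic water goes selectively at C2, the position activated by both hydroxyl groups.

Step 4
Reactants: 5 2-iodoresorcinol
Product: 6 2-iodo-1,3-bis(prop-2-en-1-yloxy)benzene
Conditions: allyl bromide (2.5 equiv), K2CO3, DMF, rt → 50 °C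
Reagents that add atoms: allyl bromide, C=CCBr
Why: Williamson etherification gives allyl ethers that tolerate the Grignard chemistry and can later be removed by Pd(0) under basic conditions that leave an epoxide intact.

Step 5
Reactants: 6 2-iodo-1,3-bis(prop-2-en-1-yloxy)benzene; 3 (2R,3S)-2,3-epoxyneryl 4-methylbenzenesulfonate
Product: 8 (2S,3R)-3-{[2,6-bis(prop-2-en-1-yloxy)phenyl]methyl}-2-methyl-2-(4-methylpent-3-en-1-yl)oxirane, via aryl Grignard reagent 7 (not isolated)
Conditions: 6 (1.5 equiv), i-PrMgCl·LiCl, THF, 0 °C; then CuBr·SMe2 (10 mol%), 3 (1.0 equiv), −30 °C → rt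
Reagents that add atoms: none
Why: Iodine–magnesium exchange followed by copper-catalysed SN2 coupling of the aryl Grignard with the primary tosylate (Kochi–Schlosser type) occurs at C1 because both epoxide carbons are hindered, so the cis-epoxide and its two stereocentres are carried over unchanged.

Step 6
Reactants: 8 bis(allyl) aryl cis-epoxide
Product: 10 (2S)-2-[(2S)-2-hydroxy-6-methylhept-5-en-2-yl]-2,3-dihydro-1-benzofuran-4-ol, via resorcinol epoxide 9 (not isolated)
Conditions: Pd(PPh3)4 (5 mol%), K2CO3, MeOH, rt → 60 °C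
Reagents that add atoms: none
Why: Pd(0)-catalysed deallylation (Tsuji–Trost allyl transfer to methanol) frees the phenoxide, which opens the epoxide by 5-exo-tet SN2 attack at the secondary carbon with inversion (R → S at C2), while the tertiary C–O bond and its (S) configuration are retained.

Step 7
Reactants: 10 dihydrobenzofuran-4-ol
Product: 11 (2S)-2-[(2S)-4-(methoxymethoxy)-2,3-dihydro-1-benzofuran-2-yl]-6-methylhept-5-en-2-ol
Conditions: MOMCl (1.2 equiv), i-Pr2NEt, CH2Cl2, 0 °C → rt
Reagents that add atoms: chloromethyl methyl ether, COCCl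
Why: Chemoselective O-alkylation of the phenol (the hindered tertiary alcohol does not react) installs the directing group for the next step.

Step 8
Reactants: 11 MOM ether
Product: 14 1-[(2S)-2-[(2S)-2-hydroxy-6-methylhept-5-en-2-yl]-4-(methoxymethoxy)-2,3-dihydro-1-benzofuran-5-yl]ethan-1-one, via dilithio species 12 (not isolated), via tetrahedral adduct 13 (not isolated)
Conditions: n-BuLi (2.5 equiv), TMEDA, THF, −78 → 0 °C; then MeC(O)N(OMe)Me, −78 → 0 °C; aqueous work-up
Reagents that add atoms: N-methoxy-N-methylacetamide, CC(=O)N(C)OC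
Why: Directed ortho-metalation places lithium at C5, the only free position ortho to the chelating OMOM group (the tertiary OH is simply deprotonated), and Weinreb-amide acylation stops at the chelated adduct, which gives the methyl ketone on work-up.

Step 9
Reactants: 15 4-hydroxybenzaldehyde
Product: 16 4-(methoxymethoxy)benzaldehyde
Conditions: MOMCl, i-Pr2NEt, CH2Cl2, 0 °C → rt
Reagents that add atoms: chloromethyl methyl ether, COCCl
Why: O-alkylation masks the phenol, which as a phenoxide would deactivate the aldehyde in the base-mediated aldol.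

Step 10
Reactants: 14 methyl ketone; 16 4-(methoxymethoxy)benzaldehyde
Product: 18 (2E)-1-[(2S)-2-[(2S)-2-hydroxy-6-methylhept-5-en-2-yl]-4-(methoxymethoxy)-2,3-dihydro-1-benzofuran-5-yl]-3-[4-(methoxymethoxy)phenyl]prop-2-en-1-one, via aldol adduct 17 (not isolated)
Conditions: KOH (50% aq., excess), EtOH, rt, 24–48 h
Reagents that add atoms: none
Why: Claisen–Schmidt crossed aldol condensation joins the methyl ketone enolate to the non-enolisable aldehyde, and E1cB dehydration gives the E-enone; neither stereocentre carries an acidic hydrogen.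

Step 11
Reactants: 18 bis-MOM chalcone
Product: 19 (2E)-1-[(2S)-4-hydroxy-2-[(2S)-2-hydroxy-6-methylhept-5-en-2-yl]-2,3-dihydro-1-benzofuran-5-yl]-3-(4-hydroxyphenyl)prop-2-en-1-one (CNP0251652.1)
Conditions: 3 M aq. HCl, MeOH, rt → 40 °C
Reagents that add atoms: none
Why: Acid-catalysed acetal cleavage (transacetalisation to methanol) removes both aryl MOM ethers under conditions mild enough for the tertiary alcohol, the trisubstituted alkene and the E-enone.

Stereochemical bookkeeping: the enantiopurity comes entirely from step 1. Step 5 leaves the epoxide untouched and step 6 is stereospecific (one inversion at C2), so no later step can scramble either centre.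

## Compound list

1 | nerol, (2Z)-3,7-dimethylocta-2,6-dien-1-ol | CC(C)=CCC/C(C)=C\CO | starting material
2 | (2R,3S)-2,3-epoxynerol, [(2R,3S)-3-methyl-3-(4-methylpent-3-en-1-yl)oxiran-2-yl]methanol | CC(C)=CCC[C@]1(C)O[C@@H]1CO | intermediate
3 | [(2R,3S)-3-methyl-3-(4-methylpent-3-en-1-yl)oxiran-2-yl]methyl 4-methylbenzenesulfonate | CC(C)=CCC[C@]1(C)O[C@@H]1COS(=O)(=O)c1ccc(C)cc1 | intermediate
4 | resorcinol, benzene-1,3-diol | Oc1cccc(O)c1 | starting material
5 | 2-iodoresorcinol, 2-iodobenzene-1,3-diol | Oc1cccc(O)c1I | intermediate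
6 | 2-iodo-1,3-bis(prop-2-en-1-yloxy)benzene | C=CCOc1cccc(OCC=C)c1I | intermediate
7 | [2,6-bis(prop-2-en-1-yloxy)phenyl]magnesium chloride | C=CCOc1cccc(OCC=C)c1[Mg]Cl | intermediate
8 | (2S,3R)-3-{[2,6-bis(prop-2-en-1-yloxy)phenyl]methyl}-2-methyl-2-(4-methylpent-3-en-1-yl)oxirane (cis-epoxide, same configuration as in 2) | CC(C)=CCC[C@]1(C)O[C@@H]1Cc1c(OCC=C)cccc1OCC=C | intermediate
9 | 2-{[(2R,3S)-3-methyl-3-(4-methylpent-3-en-1-yl)oxiran-2-yl]methyl}benzene-1,3-diol (present as its potassium phenoxide) | CC(C)=CCC[C@]1(C)O[C@@H]1Cc1c(O)cccc1O | intermediate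
10 | (2S)-2-[(2S)-2-hydroxy-6-methylhept-5-en-2-yl]-2,3-dihydro-1-benzofuran-4-ol | CC(C)=CCC[C@](C)(O)[C@@H]1Cc2c(O)cccc2O1 | intermediate
11 | (2S)-2-[(2S)-4-(methoxymethoxy)-2,3-dihydro-1-benzofuran-2-yl]-6-methylhept-5-en-2-ol | CC(C)=CCC[C@](C)(O)[C@@H]1Cc2c(OCOC)cccc2O1 | intermediate
12 | C5-lithiated lithium alkoxide of 11 | CC(C)=CCC[C@](C)(O[Li])[C@@H]1Cc2c(OCOC)c([Li])ccc2O1 | intermediate
13 | dilithium tetrahedral adduct of 12 with N-methoxy-N-methylacetamide (new aminal carbon unassigned) | CC(C)=CCC[C@](C)(O[Li])[C@@H]1Cc2c(OCOC)c(C(C)(O[Li])N(C)OC)ccc2O1 | intermediate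
14 | 1-[(2S)-2-[(2S)-2-hydroxy-6-methylhept-5-en-2-yl]-4-(methoxymethoxy)-2,3-dihydro-1-benzofuran-5-yl]ethan-1-one | CC(C)=CCC[C@](C)(O)[C@@H]1Cc2c(OCOC)c(C(C)=O)ccc2O1 | intermediate
15 | 4-hydroxybenzaldehyde | O=Cc1ccc(O)cc1 | starting material
16 | 4-(methoxymethoxy)benzaldehyde | COCOc1ccc(C=O)cc1 | intermediate
17 | 3-hydroxy-1-[(2S)-2-[(2S)-2-hydroxy-6-methylhept-5-en-2-yl]-4-(methoxymethoxy)-2,3-dihydro-1-benzofuran-5-yl]-3-[4-(methoxymethoxy)phenyl]propan-1-one (both epimers at the new carbinol) | CC(C)=CCC[C@](C)(O)[C@@H]1Cc2c(OCOC)c(C(=O)CC(O)c3ccc(OCOC)cc3)ccc2O1 | intermediate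
18 | (2E)-1-[(2S)-2-[(2S)-2-hydroxy-6-methylhept-5-en-2-yl]-4-(methoxymethoxy)-2,3-dihydro-1-benzofuran-5-yl]-3-[4-(methoxymethoxy)phenyl]prop-2-en-1-one | CC(C)=CCC[C@](C)(O)[C@@H]1Cc2c(OCOC)c(C(=O)/C=C/c3ccc(OCOC)cc3)ccc2O1 | intermediate
19 | (2E)-1-[(2S)-4-hydroxy-2-[(2S)-2-hydroxy-6-methylhept-5-en-2-yl]-2,3-dihydro-1-benzofuran-5-yl]-3-(4-hydroxyphenyl)prop-2-en-1-one | CC(C)=CCC[C@](C)(O)[C@@H]1Cc2c(ccc(C(=O)/C=C/c3ccc(O)cc3)c2O)O1 | target

## Step count and risks

Total step count: 11. Longest linear sequence: 8 steps (1 → 2 → 3 → 8 → 10 → 11 → 14 → 18 → 19; the resorcinol branch 4 → 5 → 6 → 8 onward is equally long).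

Steps most likely to fail:

Step 5 (aryl–C1 coupling). The doubly ortho-substituted Grignard may couple slowly with the tosylate, or magnesium halide may open the epoxide. The fallback sets out from 2 and makes the same bond by opening a terminal epoxide instead. Payne rearrangement–opening of 2 with PhSH and aqueous NaOH in t-BuOH at 80 °C gives (2R,3S)-3,7-dimethyl-1-(phenylsulfanyl)oct-6-ene-2,3-diol F1, with C2 inverted. S-Methylation with Me3OBF4 in CH2Cl2 gives [(2R,3S)-2,3-dihydroxy-3,7-dimethyloct-6-en-1-yl](methyl)phenylsulfonium tetrafluoroborate F2. NaH in THF closes it to the terminal epoxide (2S)-6-methyl-2-[(2S)-oxiran-2-yl]hept-5-en-2-ol F3. After deprotonating its hydroxyl with one equivalent of MeMgCl, the Grignard reagent 7 with catalytic CuI opens F3 at the unhindered CH2 to give (2S,3S)-1-[2,6-bis(prop-2-en-1-yloxy)phenyl]-3,7-dimethyloct-6-ene-2,3-diol F4. MsCl and Et3N at −10 °C sulfonylate only the secondary hydroxyl to give (2S,3S)-1-[2,6-bis(prop-2-en-1-yloxy)phenyl]-3-hydroxy-3,7-dimethyloct-6-en-2-yl methanesulfonate F5. K2CO3 in MeOH then closes the tertiary alkoxide onto C2 with a second inversion, which returns the route to 8.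

Step 8 (ortho-lithiation/acetylation). Lithiation could compete at C7, ortho to the ring oxygen, or the acylation could be low-yielding. The fallback sets out from phenol 10 and uses the free hydroxyl to direct the carbon in. Magnesium-mediated ortho-formylation (MgCl2, Et3N, paraformaldehyde, MeCN, reflux) gives (2S)-4-hydroxy-2-[(2S)-2-hydroxy-6-methylhept-5-en-2-yl]-2,3-dihydro-1-benzofuran-5-carbaldehyde F6, C5 being the only free ortho position. NaH (1 equiv) and MOMCl give (2S)-2-[(2S)-2-hydroxy-6-methylhept-5-en-2-yl]-4-(methoxymethoxy)-2,3-dihydro-1-benzofuran-5-carbaldehyde F7. MeMgBr (2.5 equiv) in THF gives (2S)-2-[(2S)-5-(1-hydroxyethyl)-4-(methoxymethoxy)-2,3-dihydro-1-benzofuran-2-yl]-6-methylhept-5-en-2-ol F8 as an epimer mixture. Dess–Martin oxidation of the benzylic alcohol returns the route to 14.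

Step 11 (final acid deprotection). The tertiary alcohol could cyclise onto the trisubstituted alkene, or the 2'-hydroxychalcone could close to a flavanone, before the para-enone MOM ether is gone. The fallback sets out from 14 and removes all acid from the chalcone stage. The carbonyl-flanked MOM ether of 14 cleaves far more easily (catalytic HCl in MeOH, 0 °C) and gives 1-[(2S)-4-hydroxy-2-[(2S)-2-hydroxy-6-methylhept-5-en-2-yl]-2,3-dihydro-1-benzofuran-5-yl]ethan-1-one F9. Claisen–Schmidt condensation of F9 with unprotected 4-hydroxybenzaldehyde 15 (large excess of 50% aq. KOH, EtOH, rt, 48–72 h, then neutralisation with AcOH) gives 19 directly.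

Further compounds
F1 | step 5 | (2R,3S)-3,7-dimethyl-1-(phenylsulfanyl)oct-6-ene-2,3-diol | CC(C)=CCC[C@](C)(O)[C@@H](O)CSc1ccccc1
F2 | step 5 | [(2R,3S)-2,3-dihydroxy-3,7-dimethyloct-6-en-1-yl](methyl)phenylsulfonium tetrafluoroborate | CC(C)=CCC[C@](C)(O)[C@@H](O)C[S+](C)c1ccccc1.F[B-](F)(F)F
F3 | step 5 | (2S)-6-methyl-2-[(2S)-oxiran-2-yl]hept-5-en-2-ol | CC(C)=CCC[C@](C)(O)[C@@H]1CO1
F4 | step 5 | (2S,3S)-1-[2,6-bis(prop-2-en-1-yloxy)phenyl]-3,7-dimethyloct-6-ene-2,3-diol | CC(C)=CCC[C@](C)(O)[C@@H](O)Cc1c(OCC=C)cccc1OCC=C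
F5 | step 5 | (2S,3S)-1-[2,6-bis(prop-2-en-1-yloxy)phenyl]-3-hydroxy-3,7-dimethyloct-6-en-2-yl methanesulfonate | CC(C)=CCC[C@](C)(O)[C@@H](OS(C)(=O)=O)Cc1c(OCC=C)cccc1OCC=C
F6 | step 8 | (2S)-4-hydroxy-2-[(2S)-2-hydroxy-6-methylhept-5-en-2-yl]-2,3-dihydro-1-benzofuran-5-carbaldehyde | CC(C)=CCC[C@](C)(O)[C@@H]1Cc2c(O)c(C=O)ccc2O1
F7 | step 8 | (2S)-2-[(2S)-2-hydroxy-6-methylhept-5-en-2-yl]-4-(methoxymethoxy)-2,3-dihydro-1-benzofuran-5-carbaldehyde | CC(C)=CCC[C@](C)(O)[C@@H]1Cc2c(OCOC)c(C=O)ccc2O1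
F8 | step 8 | (2S)-2-[(2S)-5-(1-hydroxyethyl)-4-(methoxymethoxy)-2,3-dihydro-1-benzofuran-2-yl]-6-methylhept-5-en-2-ol (both epimers at the new carbinol) | CC(C)=CCC[C@](C)(O)[C@@H]1Cc2c(OCOC)c(C(C)O)ccc2O1
F9 | step 11 | 1-[(2S)-4-hydroxy-2-[(2S)-2-hydroxy-6-methylhept-5-en-2-yl]-2,3-dihydro-1-benzofuran-5-yl]ethan-1-one | CC(C)=CCC[C@](C)(O)[C@@H]1Cc2c(O)c(C(C)=O)ccc2O1
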